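**Strategy.** Everything rests on cutting ring A of the eudesmane at C1–C2 and C5–C10. Ring A (C1–C5, C10) can hold a C3=C4 alkene, so it is a cyclohexene retron, while C6–C9 of ring B, together with the C7 carbinol side chain, is the carbon chain of ozonised (R)-α-terpineol. One intramolecular Diels–Alder reaction of an acyclic (2E,8E)-trienal, whose diene and β-methyl enal are joined by that four-carbon chain, forms both rings, both bonds and the C1, C5 and C10 stereocentres under control of C7. The C1 aldehyde then carries the aryl and isobutyl groups, and the C3=C4 alkene becomes the 4α-carbinol.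

Key step: step 7

Remark on numbering: from compound 13 on, eudesmane numbering is used (decalin C1–C10, C11 the carbinol carbon on C7, C1' the benzylic carbon); β is the face of the C10 methyl group.
Remark on design: the hydroxyl group is silylated before the ring is cleaved, so that the keto aldehyde stays open-chain; the trienal is the (6R) isomer that (R)-α-terpineol delivers; the enal is reached through an N-methoxy-N-methylamide, which saves a redox step.
Assumption: the tertiary triethylsilyl ether is taken to last until the final acid treatment; both Lewis-acid steps are therefore run at −78 °C.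

Step 1
Reactants: 1 (R)-α-terpineol
Product: 2 (R)-α-terpineol triethylsilyl ether
Conditions: Et3SiOTf, 2,6-lutidine, CH2Cl2, 0 °C → rt
Reagents that add atoms: triethylsilyl trifluoromethanesulfonate, CC[Si](CC)(CC)OS(=O)(=O)C(F)(F)F
Why: O-Silylation of a hindered tertiary alcohol with a silyl triflate and a non-nucleophilic base is routine and does not touch the stereocentre; masking the hydroxyl group now prevents lactol formation after ring cleavage.

Step 2
Reactants: 2 (R)-α-terpineol triethylsilyl ether
Product: 4 (3R)-6-oxo-3-[2-(triethylsilyloxy)propan-2-yl]heptanal, via secondary ozonide 3 (not isolated)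
Conditions: O3, CH2Cl2, −78 °C; then PPh3, −78 °C → rt
Reagents that add atoms: ozone, [O-][O+]=O
Why: Ozonolysis with reductive work-up cleaves the only C=C bond to the methyl ketone and the aldehyde; the stereocentre is β to the aldehyde, is not enolisable and stays as it is.

Step 3
Reactants: 4 (3R)-6-oxo-3-[2-(triethylsilyloxy)propan-2-yl]heptanal; 5 2-(triphenylphosphoranylidene)propanal
Product: 6 (2E,5R)-2-methyl-8-oxo-5-[2-(triethylsilyloxy)propan-2-yl]non-2-enal
Conditions: toluene, 90 °C
Reagents that add atoms: none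
Why: Wittig olefination with a formyl-stabilised ylide takes the aldehyde only, since the methyl ketone is inert to stabilised ylides, and gives the E trisubstituted enal through the reversible, product-like addition typical of such ylides.

Step 4
Reactants: 6 (2E,5R)-2-methyl-8-oxo-5-[2-(triethylsilyloxy)propan-2-yl]non-2-enal
Product: 7 (5R,7E)-8-methyl-5-[2-(triethylsilyloxy)propan-2-yl]deca-7,9-dien-2-one
Conditions: Ph3PCH3Br (1.05 equiv), KOtBu, THF, 0 °C; then 6, −78 → 0 °C
Reagents that add atoms: methyltriphenylphosphonium bromide, C[P+](c1ccccc1)(c1ccccc1)c1ccccc1.[Br-]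
Why: Wittig methylenation with the non-stabilised ylide is much faster at the aldehyde than at the methyl ketone, so one equivalent at low temperature should convert the enal carbonyl only and leave the E trisubstituted alkene as the inner bond of the diene.

Step 5
Reactants: 7 (5R,7E)-8-methyl-5-[2-(triethylsilyloxy)propan-2-yl]deca-7,9-dien-2-one; 8 diethyl {2-[methoxy(methyl)amino]-2-oxoethyl}phosphonate
Product: 10 (2E,6R,8E)-N-methoxy-N,3,9-trimethyl-6-[2-(triethylsilyloxy)propan-2-yl]undeca-2,8,10-trienamide, via sodium phosphonate carbanion 9 (not isolated)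
Conditions: 8, NaH, THF, 0 °C → rt; then 7, rt → 50 °C; chromatography to remove the minor Z isomer
Reagents that add atoms: none
Why: Horner–Wadsworth–Emmons olefination of the methyl ketone with the amide-stabilised phosphonate carbanion gives the trisubstituted unsaturated amide, and the reversible addition favours the E isomer with the amide trans to the longer chain.

Step 6
Reactants: 10 (2E,6R,8E)-N-methoxy-N,3,9-trimethyl-6-[2-(triethylsilyloxy)propan-2-yl]undeca-2,8,10-trienamide
Product: 12 (2E,6R,8E)-3,9-dimethyl-6-[2-(triethylsilyloxy)propan-2-yl]undeca-2,8,10-trienal, via aluminium hemiaminal 11 (not isolated)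
Conditions: i-Bu2AlH (1.3 equiv), THF, −78 °C; then aqueous potassium sodium tartrate
Reagents that add atoms: none
Why: Hydride reduction of an N-methoxy-N-methylamide stops at the chelated tetrahedral aluminium hemiaminal, which releases the aldehyde only on hydrolysis, so neither over-reduction nor loss of the E geometry is expected.

Step 7
Reactants: 12 (2E,6R,8E)-3,9-dimethyl-6-[2-(triethylsilyloxy)propan-2-yl]undeca-2,8,10-trienal
Product: 13 11-(triethylsilyloxy)eudesm-3-ene-1β-carbaldehyde (trans-fused; 1β-CHO, 5α-H, 7β side chain, 10β-CH3)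
Conditions: Me2AlCl (1.2 equiv), CH2Cl2, −78 → −20 °C
Reagents that add atoms: none
Why: Me2AlCl binds the formyl oxygen and lowers the LUMO of the C10=C1 enal, so that the C2=C3–C4=C5 diene adds in a concerted, asynchronous, suprafacial [4+2] cycloaddition that forms C1–C2 and C5–C10. The closest known reaction type is the Lewis-acid-promoted type 1 intramolecular Diels–Alder reaction of E 1,7,9-decatrienes that carry the carbonyl activator at the chain end, which gives trans-fused octalins. Ring A closes as the new cyclohexene through both new bonds, and ring B closes in the fused mode as the six-membered tether ring through C5–C10, its C6–C9 chain lying in a chair. C1 is fixed by the E enal geometry, which the suprafacial addition carries over so that the formyl group and the C10 methyl group are cis; C5 and C10 are fixed relative to each other by the endo arrangement (formyl under the diene), which puts H5 trans to the C10 methyl group; the absolute sense of all three is fixed by C7, whose bulky silyloxyisopropyl group takes the equatorial site of the chair. The step needs endo over exo selectivity and one diene face: complexation of the terminal formyl group secures the first and the resident C7 centre the second. Me2AlCl is also a proton scavenger, which protects the acid-sensitive diene and the tertiary silyl ether.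

Step 8
Reactants: 13 11-(triethylsilyloxy)eudesm-3-ene-1β-carbaldehyde; 14 1,3,5-trimethoxybenzene
Product: 16 (2,4,6-trimethoxyphenyl)[11-(triethylsilyloxy)eudesm-3-en-1β-yl]methanol, via 2,4,6-trimethoxyphenyllithium 15 (not isolated)
Conditions: 14, n-BuLi, THF, 0 °C → rt; then 13, −78 → 0 °C; then H2O
Reagents that add atoms: none
Why: Directed ortho-lithiation of 14 between two methoxy groups gives a hindered aryllithium that adds 1,2 to the aldehyde; the new carbinol centre is left uncontrolled because the next step ionises it.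

Step 9
Reactants: 16 (2,4,6-trimethoxyphenyl)[11-(triethylsilyloxy)eudesm-3-en-1β-yl]methanol (both epimers); 17 trimethyl(2-methylallyl)silane
Product: 18 (1'S)-1β-[3-methyl-1-(2,4,6-trimethoxyphenyl)but-3-en-1-yl]-11-(triethylsilyloxy)eudesm-3-ene
Conditions: 17 (3 equiv), BF3·OEt2 (1.2 equiv), CH2Cl2, −78 °C
Reagents that add atoms: none
Why: BF3·OEt2 ionises the electron-rich benzylic alcohol to a planar, quinone-methide-like cation that the allylsilane captures at its CH2 terminus with loss of silicon (Hosomi–Sakurai-type SN1 allylation); allylic 1,3-strain against the ortho methoxy group turns the C1–H bond into the cation plane, quaternary C10 covers one face, and attack past C2 should set (1'S).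

Step 10
Reactants: 18 (1'S)-1β-[3-methyl-1-(2,4,6-trimethoxyphenyl)but-3-en-1-yl]-11-(triethylsilyloxy)eudesm-3-ene
Product: 19 (1'S)-1β-[3-methyl-1-(2,4,6-trimethoxyphenyl)butyl]-11-(triethylsilyloxy)eudesm-3-ene
Conditions: H2 (1 atm), RhCl(PPh3)3 (5 mol %), toluene/EtOH, rt
Reagents that add atoms: none
Why: Homogeneous hydrogenation with RhCl(PPh3)3 reduces the unhindered 1,1-disubstituted alkene and leaves the trisubstituted ring alkene, the arene and the silyl ether alone; no stereocentre is formed.

Step 11
Reactants: 19 (1'S)-1β-[3-methyl-1-(2,4,6-trimethoxyphenyl)butyl]-11-(triethylsilyloxy)eudesm-3-ene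
Product: 20 (1'S)-3α,4α-epoxy-1β-[3-methyl-1-(2,4,6-trimethoxyphenyl)butyl]-11-(triethylsilyloxy)eudesmane
Conditions: mCPBA (1.1 equiv), NaHCO3, CH2Cl2, 0 °C
Reagents that add atoms: 3-chloroperoxybenzoic acid, O=C(OO)c1cccc(Cl)c1
Why: Prilezhaev epoxidation of the trisubstituted C3=C4 bond takes place from the α face because the axial C10 methyl group covers the β face of ring A; the buffer protects the silyl ether and the arene reacts far more slowly than the alkene.

Step 12
Reactants: 20 (1'S)-3α,4α-epoxy-1β-[3-methyl-1-(2,4,6-trimethoxyphenyl)butyl]-11-(triethylsilyloxy)eudesmane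
Product: 21 (1'S)-1β-[3-methyl-1-(2,4,6-trimethoxyphenyl)butyl]-11-(triethylsilyloxy)eudesman-4α-ol
Conditions: LiAlH4, THF, reflux; then H2O
Reagents that add atoms: none
Why: Hydride opens the oxirane in an SN2 reaction at the secondary C3 from the β face, since attack at the fully substituted C4 under the C10 methyl group is blocked, so the C4–O bond keeps its α orientation and the tertiary 4α-alcohol with a 4β-methyl group results.

Step 13
Reactants: 21 (1'S)-1β-[3-methyl-1-(2,4,6-trimethoxyphenyl)butyl]-11-(triethylsilyloxy)eudesman-4α-ol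
Product: 22 (1'S)-1β-[1-(3,5-dibromo-2,4,6-trimethoxyphenyl)-3-methylbutyl]-11-(triethylsilyloxy)eudesman-4α-ol
Conditions: NBS (2.1 equiv), MeCN, 0 °C, dark
Reagents that add atoms: N-bromosuccinimide, O=C1CCC(=O)N1Br
Why: Electrophilic aromatic bromination at the two remaining ring positions, each flanked by two methoxy groups, is fast under ionic conditions that leave the tertiary alcohol, the silyl ether and the benzylic C–H bond alone.

Step 14
Reactants: 22 (1'S)-1β-[1-(3,5-dibromo-2,4,6-trimethoxyphenyl)-3-methylbutyl]-11-(triethylsilyloxy)eudesman-4α-ol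
Product: 25 2,4,6-trimethoxy-5-{(1S)-1-[4α-hydroxy-11-(triethylsilyloxy)eudesman-1β-yl]-3-methylbutyl}benzene-1,3-dicarbaldehyde, via trilithio arene 23 (not isolated), via bis(hemiaminal) lithium alkoxide 24 (not isolated)
Conditions: t-BuLi (5.5 equiv), THF, −78 °C; then DMF, −78 → 0 °C; then H2O
Reagents that add atoms: N,N-dimethylformamide, CN(C)C=O
Why: After deprotonation of the hydroxyl group, bromine–lithium exchange gives at each site an aryllithium held by two ortho methoxy groups, and formylation with DMF runs through hemiaminal alkoxides that release the aldehydes only on hydrolysis, which prevents over-addition.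

Step 15
Reactants: 25 2,4,6-trimethoxy-5-{(1S)-1-[4α-hydroxy-11-(triethylsilyloxy)eudesman-1β-yl]-3-methylbutyl}benzene-1,3-dicarbaldehyde
Product: 27 target, via trisodium triphenoxide 26 (not isolated)
Conditions: NaSEt (excess), DMF, 120 °C; then 2 M HCl, THF, rt
Reagents that add atoms: none
Why: Thiolate SN2 demethylation should work because every methoxy group is ortho to a formyl group (vinylogous ester, stabilised phenoxide leaving group) and the basic, non-ionising medium spares the tertiary alcohols; dilute acid then protonates the phenoxides and hydrolyses the tertiary Si–O bond without dehydration.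

**Compound list**

1 | (R)-α-terpineol, 2-[(1R)-4-methylcyclohex-3-en-1-yl]propan-2-ol | CC1=CC[C@@H](CC1)C(C)(C)O | starting material
2 | (R)-α-terpineol triethylsilyl ether | CC1=CC[C@@H](CC1)C(C)(C)O[Si](CC)(CC)CC | intermediate
3 | secondary ozonide of 2 (1,2,4-trioxolane bridging the former alkene carbons; acetal carbons as a mixture) | CC12CC[C@@H](C(C)(C)O[Si](CC)(CC)CC)CC(OO1)O2 | intermediate (not isolated)
4 | (3R)-6-oxo-3-[2-(triethylsilyloxy)propan-2-yl]heptanal | CC(=O)CC[C@H](CC=O)C(C)(C)O[Si](CC)(CC)CC | intermediate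
5 | 2-(triphenylphosphoranylidene)propanal | CC(C=O)=P(c1ccccc1)(c1ccccc1)c1ccccc1 | starting material
6 | (2E,5R)-2-methyl-8-oxo-5-[2-(triethylsilyloxy)propan-2-yl]non-2-enal | CC(=O)CC[C@H](C/C=C(\C)C=O)C(C)(C)O[Si](CC)(CC)CC | intermediate
7 | (5R,7E)-8-methyl-5-[2-(triethylsilyloxy)propan-2-yl]deca-7,9-dien-2-one | CC(=O)CC[C@H](C/C=C(\C)C=C)C(C)(C)O[Si](CC)(CC)CC | intermediate
8 | diethyl {2-[methoxy(methyl)amino]-2-oxoethyl}phosphonate | CCOP(=O)(CC(=O)N(C)OC)OCC | starting material
9 | sodium carbanion of phosphonate 8 | [Na+].CCOP(=O)([CH-]C(=O)N(C)OC)OCC | intermediate (not isolated)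
10 | (2E,6R,8E)-N-methoxy-N,3,9-trimethyl-6-[2-(triethylsilyloxy)propan-2-yl]undeca-2,8,10-trienamide | C=C/C(C)=C/C[C@H](C(C)(C)O[Si](CC)(CC)CC)CC/C(C)=C/C(=O)N(C)OC | intermediate
11 | O-diisobutylaluminium hemiaminal from 10 (tetrahedral adduct, carbinol carbon undefined) | C=C/C(C)=C/C[C@H](C(C)(C)O[Si](CC)(CC)CC)CC/C(C)=C/C(O[Al](CC(C)C)CC(C)C)N(C)OC | intermediate (not isolated)
12 | (2E,6R,8E)-3,9-dimethyl-6-[2-(triethylsilyloxy)propan-2-yl]undeca-2,8,10-trienal | C=C/C(C)=C/C[C@H](C(C)(C)O[Si](CC)(CC)CC)CC/C(C)=C/C=O | intermediate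
13 | 11-(triethylsilyloxy)eudesm-3-ene-1β-carbaldehyde (trans-fused; 1β-CHO, 5α-H, 7β side chain, 10β-CH3) | O=C[C@@H]1CC=C(C)[C@@H]2C[C@H](C(C)(C)O[Si](CC)(CC)CC)CC[C@]21C | intermediate
14 | 1,3,5-trimethoxybenzene | COc1cc(OC)cc(OC)c1 | starting material
15 | 2,4,6-trimethoxyphenyllithium | [Li]c1c(OC)cc(OC)cc1OC | intermediate (not isolated)
16 | (2,4,6-trimethoxyphenyl)[11-(triethylsilyloxy)eudesm-3-en-1β-yl]methanol (both carbinol epimers) | COc1cc(OC)c(C(O)[C@@H]2CC=C(C)[C@@H]3C[C@H](C(C)(C)O[Si](CC)(CC)CC)CC[C@]32C)c(OC)c1 | intermediate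
17 | trimethyl(2-methylallyl)silane | C=C(C)C[Si](C)(C)C | starting material
18 | (1'S)-1β-[3-methyl-1-(2,4,6-trimethoxyphenyl)but-3-en-1-yl]-11-(triethylsilyloxy)eudesm-3-ene | C=C(C)C[C@H](c1c(OC)cc(OC)cc1OC)[C@@H]1CC=C(C)[C@@H]2C[C@H](C(C)(C)O[Si](CC)(CC)CC)CC[C@]21C | intermediate
19 | (1'S)-1β-[3-methyl-1-(2,4,6-trimethoxyphenyl)butyl]-11-(triethylsilyloxy)eudesm-3-ene | CC(C)C[C@H](c1c(OC)cc(OC)cc1OC)[C@@H]1CC=C(C)[C@@H]2C[C@H](C(C)(C)O[Si](CC)(CC)CC)CC[C@]21C | intermediate
20 | (1'S)-3α,4α-epoxy-1β-[3-methyl-1-(2,4,6-trimethoxyphenyl)butyl]-11-(triethylsilyloxy)eudesmane | CC(C)C[C@H](c1c(OC)cc(OC)cc1OC)[C@@H]1C[C@H]2O[C@@]2(C)[C@@H]3C[C@H](C(C)(C)O[Si](CC)(CC)CC)CC[C@]31C | intermediate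
21 | (1'S)-1β-[3-methyl-1-(2,4,6-trimethoxyphenyl)butyl]-11-(triethylsilyloxy)eudesman-4α-ol (4β-CH3) | CC(C)C[C@H](c1c(OC)cc(OC)cc1OC)[C@@H]1CC[C@@](C)(O)[C@@H]2C[C@H](C(C)(C)O[Si](CC)(CC)CC)CC[C@]21C | intermediate
22 | (1'S)-1β-[1-(3,5-dibromo-2,4,6-trimethoxyphenyl)-3-methylbutyl]-11-(triethylsilyloxy)eudesman-4α-ol | CC(C)C[C@H](c1c(OC)c(Br)c(OC)c(Br)c1OC)[C@@H]1CC[C@@](C)(O)[C@@H]2C[C@H](C(C)(C)O[Si](CC)(CC)CC)CC[C@]21C | intermediate
23 | trilithio species from 22 (lithium 4α-alkoxide, aryl positions 3 and 5 lithiated) | CC(C)C[C@H](c1c(OC)c([Li])c(OC)c([Li])c1OC)[C@@H]1CC[C@@](C)(O[Li])[C@@H]2C[C@H](C(C)(C)O[Si](CC)(CC)CC)CC[C@]21C | intermediate (not isolated)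
24 | bis(dimethylamino lithium alkoxide) adduct of 23 and DMF (hemiaminal carbons undefined) | CC(C)C[C@H](c1c(OC)c(C(O[Li])N(C)C)c(OC)c(C(O[Li])N(C)C)c1OC)[C@@H]1CC[C@@](C)(O[Li])[C@@H]2C[C@H](C(C)(C)O[Si](CC)(CC)CC)CC[C@]21C | intermediate (not isolated)
25 | 2,4,6-trimethoxy-5-{(1S)-1-[4α-hydroxy-11-(triethylsilyloxy)eudesman-1β-yl]-3-methylbutyl}benzene-1,3-dicarbaldehyde | CC(C)C[C@H](c1c(OC)c(C=O)c(OC)c(C=O)c1OC)[C@@H]1CC[C@@](C)(O)[C@@H]2C[C@H](C(C)(C)O[Si](CC)(CC)CC)CC[C@]21C | intermediate
26 | trisodium triphenoxide of the 11-O-triethylsilyl derivative of the target | CC(C)C[C@H](c1c([O-])c(C=O)c([O-])c(C=O)c1[O-])[C@@H]1CC[C@@](C)(O)[C@@H]2C[C@H](C(C)(C)O[Si](CC)(CC)CC)CC[C@]21C.[Na+].[Na+].[Na+] | intermediate (not isolated)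
27 | 2,4,6-trihydroxy-5-[(1S)-1-(4α,11-dihydroxyeudesman-1β-yl)-3-methylbutyl]benzene-1,3-dicarbaldehyde | CC(C)C[C@H](c1c(O)c(C=O)c(O)c(C=O)c1O)[C@@H]1CC[C@@](C)(O)[C@@H]2C[C@H](C(C)(C)O)CC[C@]21C | target

**Step count and risks**

Total step count: 15. Longest linear sequence: 15 steps, from 1 to 27; carbanion 9 and aryllithium 15 are made in the flask.

The three steps most likely to fail:

Step 7, the cycloaddition. The β,β-disubstituted enal may react too slowly at low temperature, and warming could erode endo selectivity or let the Lewis acid attack the diene. The fallback replaces the Lewis-acid-complexed aldehyde by a cationic dienophile. From 12, 1,2-bis(trimethylsilyloxy)ethane and catalytic Me3SiOTf in CH2Cl2 at −78 °C would give the ethylene acetal of trienal 12 F1. The same acid opens the acetal reversibly to an alkoxy-substituted allyl cation, a far stronger dienophile, and an ionic Diels–Alder reaction through the same endo, chair-tether arrangement would give the ethylene acetal of aldehyde 13 F2. Hydrolysis with pyridinium p-toluenesulfonate in wet acetone returns to the route at 13.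

Step 9, the benzylic allylation. Facial selectivity in the capture of the cation may be poor or may favour the (1'R) epimer. The fallback reverses the order in which carbon and hydrogen arrive at C1'. From 16, oxidation with Dess–Martin periodinane would give the aryl ketone F3, and addition of 2-methylallylmagnesium chloride the tertiary benzylic carbinol F4. Ionic hydrogenation (Et3SiH, BF3·OEt2, CH2Cl2, −78 °C) would then deliver hydride to the face of the tertiary cation that the allylsilane took before, which gives the opposite configuration at C1' and rejoins the route at 18.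

Step 14, the double exchange and formylation. The second bromine–lithium exchange may stay incomplete, or the dianion may be protonated, so that mono-formylated material results. The fallback avoids organolithium intermediates. From 22, double Suzuki–Miyaura vinylation (potassium vinyltrifluoroborate, Pd(OAc)2, 2-dicyclohexylphosphino-2',6'-dimethoxybiphenyl, K2CO3, toluene/H2O, 90 °C) would give the 3,5-divinyl arene F5. Lemieux–Johnson cleavage of both vinyl groups (OsO4 cat., NaIO4, 2,6-lutidine, dioxane/H2O) rejoins the route at 25.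

**Further compounds**

F1 | step 7 | ethylene acetal (1,3-dioxolane) of trienal 12 | C=C/C(C)=C/C[C@H](C(C)(C)O[Si](CC)(CC)CC)CC/C(C)=C/C1OCCO1
F2 | step 7 | ethylene acetal (1,3-dioxolane) of aldehyde 13 | O1CCOC1[C@@H]2CC=C(C)[C@@H]3C[C@H](C(C)(C)O[Si](CC)(CC)CC)CC[C@]32C
F3 | step 9 | (2,4,6-trimethoxyphenyl)[11-(triethylsilyloxy)eudesm-3-en-1β-yl]methanone | COc1cc(OC)c(C(=O)[C@@H]2CC=C(C)[C@@H]3C[C@H](C(C)(C)O[Si](CC)(CC)CC)CC[C@]32C)c(OC)c1
F4 | step 9 | 3-methyl-1-(2,4,6-trimethoxyphenyl)-1-[11-(triethylsilyloxy)eudesm-3-en-1β-yl]but-3-en-1-ol (both carbinol epimers) | C=C(C)CC(O)(c1c(OC)cc(OC)cc1OC)[C@@H]1CC=C(C)[C@@H]2C[C@H](C(C)(C)O[Si](CC)(CC)CC)CC[C@]21C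
F5 | step 14 | (1'S)-1β-[1-(3,5-diethenyl-2,4,6-trimethoxyphenyl)-3-methylbutyl]-11-(triethylsilyloxy)eudesman-4α-ol | CC(C)C[C@H](c1c(OC)c(C=C)c(OC)c(C=C)c1OC)[C@@H]1CC[C@@](C)(O)[C@@H]2C[C@H](C(C)(C)O[Si](CC)(CC)CC)CC[C@]21C
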